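## Analysis of the target

The target is a germacranolide. In germacrane numbering, C1–C10 form the ten-membered ring, C14 sits on C10, C15 on C4, and C11–C13 form the lactone arm. An oxygen links C3 and C10, so that C3, C2, C1, C10 and this oxygen form an oxolane that bridges the ring (an 11-oxabicyclo[6.2.1]undecene). An α-methylene γ-lactone is fused at C6–C7, and C4=C5 is a Z trisubstituted alkene.

The ring stereocentres are 3S, 6S, 7R, 8R and 10R, and the 2-methylbutanoate carries an (R) centre. The oxygen bridge, the lactone oxygen on C6, C11 on C7 and the acyloxy group on C8 all lie on one face of the ring (the lactone is cis-fused); the C3 hydroxyl and C14 lie on the other. C3 is a hemiketal tied to C10 through the bridge, so it sets itself once C10 is fixed. The real stereochemical problems are the remote quaternary C10 and the contiguous triad C6–C7–C8.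

Sensitive groups are the hemiketal (ring–chain tautomerism), the α-methylene lactone (Michael acceptor), the epimerizable α-centre of the ester and the allylic lactone carbinol. What makes the synthesis hard is closing a ten-membered ring that holds a Z alkene, and the fact that O6 and O8 are both γ to C12 and both cis to C11, so lactone regiochemistry has to be enforced.

The strategy rests on one feature: C3 and C6 are oxygenated 1,4 across the Z C4=C5 bond that carries C15 on C4. This is the pattern left by two-electron oxidation of a 2,5-dialkyl-3-methylfuran. The C10 oxygen sits three carbons from C3, placed to capture that carbon in a five-membered ring.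

## Retrosynthetic reasoning

**29 back to 26 and 27 (ester C–O at C8, silyl ether at C14).** The primary C14 hydroxyl is freed last from 28. The 2-methylbutanoate is attached just before that, by acylating the only secondary hydroxyl of 26 with acid 27. Putting the ester on this late keeps its α-centre away from every strongly basic step.

**26 back to 22 (C11=C13).** The exocyclic methylene is cut to the saturated lactone 22. It is introduced through the lactone enolate while O8 and the hemiketal oxygen are silylated (25), so that no alkoxide can trigger translactonization or hemiketal opening, and no second ester competes for the base.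

**22 back to 19 (lactone C12–O6 and the C6–H bond).** The lactone is opened to a C6 ketone with a pendant methyl ester. O8 is silylated (20) before the C6 carbinol exists. Otherwise O6 and O8, which are locally equivalent and both cis to C11, would compete for C12. The forward reduction must place O6 cis to C11.

**19 back to 18 (C7–C8).** The ten-membered ring is cut at C7–C8, an aldol bond between the C6 ketone and a C8 aldehyde. This is the one ring bond that can be made from the carbonyl groups the furan oxidation leaves behind. The Z alkene and the oxolane already hold the two ends close. The forward reaction must enolize only toward C7, which holds as long as C3 stays ketalized, and must set C7 and C8 anti.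

**18 back to 16 (unmasking).** The C6 ketone and C3 hemiketal come from hydrolysis of the methoxy spiroketal. The C8 aldehyde comes from a terminal alkene by oxidative cleavage (17). An allyl group is used as the latent aldehyde for two reasons: it is inert to every earlier step including the electrolysis, and the allylic alcohol that carries it (7) is made in one step.

**16 back to 15 (C3–O bond, oxolane ring; the key disconnection).** The spiroketal is the two-electron oxidation product of furan 15. The four furan carbons become C3–C6. The forward step must attach the C10 hydroxyl to C3 and an external methoxy group to C6. The Z geometry and the C15 methyl come with the furan.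

**15 back to 11 and 13 (the propanoate arm).** The C7–C11–C12 chain is removed to the free furan α-position of 11. Forward, formylation (12), olefination with 13 (14) and conjugate reduction are used. This is placed after the fragment union because an ester would not survive the carbanion chemistry of that union.

**11 back to 4 and 9 (C1–C2).** The bond between the furylmethyl carbon and the epoxide methylene is cut. The nucleophile is the sulfonyl-stabilized carbanion of 4, which reacts only at the exocyclic carbon; unstabilized furylmethyl metals are ambident and their halide precursors are unstable. The sulfonyl group of 10 is then removed reductively.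

**9 back to 5 and 6; 4 back to 1.** Epoxide 9 comes from the Sharpless epoxidation of allylic alcohol 7 (via 8), which fixes C10. Alcohol 7 comes from 5 and 6 by carbomagnesiation. Sulfone 4 comes from acid 1 through alcohol 2.

## Alternatives that were turned down

**Alternative 1: ozonolytic opening of an octalin.** The ten-membered ring is seen as the periphery of two fused six-membered rings. The key step is ozonolysis with reductive work-up of the tetrasubstituted ring-fusion alkene of octalin lactone A2, giving the cyclodecane-3,8-dione A1.
- For: no macrocyclization is needed, and C6, C7 and C10 can be set with cyclohexane stereocontrol before the ring is opened. Cleavage of a tetrasubstituted alkene is dependable. On ring formation this is stronger than the aldol closure used here.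
- Against: A1 has C4 as a saturated methine and C8 as a ketone. The Z C4=C5 alkene would have to be introduced by regioselective dehydrogenation toward a tertiary α-carbon with control of geometry in a medium ring. C8 needs a face-selective reduction. A 1,6-diketone in a cyclodecane invites transannular aldol reaction. The methylene lactone is still missing, and the dearomatization route to A2 is long.
- Comparison: the chosen route accepts a harder ring closure but obtains the alkene geometry, the C15 methyl and both oxygens at C3 and C6 in one operation.

**Alternative 2: keto sulfone carbanion opening an epoxide.** C1–C2 and the C3–O bridge bond are cut together. The C2 carbanion of the epoxy β-keto sulfone A4 attacks the epoxide methylene, closing the ten-membered ring, and the liberated C10 alkoxide adds to the C3 ketone to give the sulfonyl hemiketal A3.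
- For: the whole C6–C7–C8 triad, the lactone and the ester are in place before cyclization, so no diastereoselective macrocyclic aldol is needed. On stereocontrol of C7 and C8 this is stronger than the chosen route. The bridged hemiketal forms in the same step.
- Against: a doubly stabilized carbanion is a poor nucleophile toward an unactivated epoxide. Both epoxide carbons lie inside the forming ring, which demands a strained collinear approach. The basic or Lewis acidic conditions needed expose a Z enone with the lactone oxygen as a γ leaving group at C6, an epimerizable ester and an enolate oxygen that can alkylate instead of carbon. A4 also needs the Z trisubstituted enone built by separate means, and a reductive desulfonylation next to the hemiketal follows.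
- Comparison: the chosen route offers a furan as a stable carrier of the Z ene-dione and reveals it only when needed.

**Alternative 3: Wittig–Still ring contraction.** The same C7–C8 bond is made by a sigmatropic shift. Tin–lithium exchange in the thirteen-membered α-stannyl allyl ether A6 triggers a [2,3] shift to the bicyclic homoallylic alcohol A5, creating the C11=C13 methylene at the same time.
- For: a thirteen-membered ether is easier to close than a ten-membered carbocycle. One step forms C7–C8, the C8 carbinol and the exocyclic alkene. This is better step economy at that point than the chosen route, which needs a separate methylenation, and the ordered transition state transfers stereochemistry well.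
- Against: A6 must already contain the Z alkene, the C3 ketal, the C6 carbinol and a configurationally defined α-alkoxystannane, so the effort moves into a long precursor synthesis. The contraction builds transannular strain, which favours the competing [1,2] shift. A5 has C12 at the alcohol level, so oxidation and lactonization remain. Organotin reagents are needed.
- Comparison: the chosen route reaches its cyclization substrate in fewer steps, because the furan supplies C3–C6 ready-made.

Key step: step 11

Remark on the chemistry: centres that arise as epimeric mixtures and are later erased (the sulfonyl carbon of 10, the ketal carbons of 16 and 17, the hemiketal carbon of 18, C11 of 23 and 24) are written without configuration; 18 is drawn as its C3 hemiketal, one of several ring–chain tautomers.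

## Route

Step 1
Reactants: 1 3-methylfuran-2-carboxylic acid
Product: 2 (3-methylfuran-2-yl)methanol
Conditions: LiAlH4, THF, 0 °C to rt
Reagents that add atoms: none
Why: Hydride reduction of a carboxylic acid to the primary alcohol; the furan ring is inert to LiAlH4.

Step 2
Reactants: 2 (3-methylfuran-2-yl)methanol
Product: 4 3-methyl-2-[(phenylsulfonyl)methyl]furan, via chloride 3 (not isolated)
Conditions: MsCl, Et3N, LiCl, THF, −20 to 0 °C; then PhSO2Na, DMF, rt
Reagents that add atoms: sodium benzenesulfinate [Na+].[O-]S(=O)c1ccccc1; lithium chloride [Li+].[Cl-] (chlorine of intermediate 3 only)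
Why: Nucleophilic substitution: the furfuryl alcohol is activated in the cold, collapses to chloride 3 and is displaced by the soft sulfinate at sulfur to give the sulfone. The sulfonyl group later stabilizes the carbanion and fixes C–C bond formation at the exocyclic carbon, which an unstabilized furylmethyl metal (ambident, from an unstable halide) would not do reliably.

Step 3
Reactants: 5 prop-2-yn-1-ol; 6 allylmagnesium bromide
Product: 7 2-methylidenepent-4-en-1-ol
Conditions: 6 (2.5 equiv), CuI (5 mol %), Et2O, −10 °C to rt; aq NH4Cl
Reagents that add atoms: none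
Why: Hydroxyl-directed carbomagnesiation of a propargylic alcohol: the magnesium alkoxide delivers the allyl group to the inner alkyne carbon and protonation of the vinylmagnesium intermediate gives the 2-substituted allylic alcohol in one step.

Step 4
Reactants: 7 2-methylidenepent-4-en-1-ol
Product: 8 (R)-[2-(prop-2-en-1-yl)oxiran-2-yl]methanol
Conditions: Ti(OiPr)4 (10 mol %), D-(−)-diisopropyl tartrate (12 mol %), t-BuOOH, 4 Å sieves, CH2Cl2, −25 °C
Reagents that add atoms: tert-butyl hydroperoxide CC(C)(C)OO
Why: Sharpless asymmetric epoxidation: only the allylic-alcohol alkene is bound to titanium, and the D-(−)-tartrate delivers oxygen to the face that gives the (R)-epoxy alcohol, by analogy with (R)-2-methylglycidol from methallyl alcohol; this sets C10. Catalytic loading, sieves and low temperature limit opening of the sensitive 2,2-disubstituted epoxy alcohol.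

Step 5
Reactants: 8 (R)-[2-(prop-2-en-1-yl)oxiran-2-yl]methanol
Product: 9 (S)-tert-butyl(dimethyl){[2-(prop-2-en-1-yl)oxiran-2-yl]methoxy}silane
Conditions: TBSCl, imidazole, CH2Cl2, 0 °C
Reagents that add atoms: tert-butyldimethylsilyl chloride CC(C)(C)[Si](C)(C)Cl
Why: Silyl ether formation at the primary alcohol; the descriptor changes from R to S only because of CIP priorities.

Step 6
Reactants: 4 3-methyl-2-[(phenylsulfonyl)methyl]furan; 9 (S)-tert-butyl(dimethyl){[2-(prop-2-en-1-yl)oxiran-2-yl]methoxy}silane
Product: 10 (2S)-1-{[tert-butyl(dimethyl)silyl]oxy}-2-[2-(3-methylfuran-2-yl)-2-(phenylsulfonyl)ethyl]pent-4-en-2-ol (both epimers at the sulfonyl carbon)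
Conditions: n-BuLi, THF, −78 °C; then 9, BF3·OEt2, −78 °C; aq NH4Cl
Reagents that add atoms: none
Why: Alkylation of an α-sulfonyl carbanion by a 2,2-disubstituted epoxide at its unsubstituted carbon, as in sulfone/isobutylene oxide couplings; BF3 activation lets the stabilized furfuryl anion react at −78 °C. The C10 centre is not touched, and the new sulfonyl-bearing centre is removed in the next step.

Step 7
Reactants: 10 (2S)-1-{[tert-butyl(dimethyl)silyl]oxy}-2-[2-(3-methylfuran-2-yl)-2-(phenylsulfonyl)ethyl]pent-4-en-2-ol
Product: 11 (2R)-1-{[tert-butyl(dimethyl)silyl]oxy}-2-[2-(3-methylfuran-2-yl)ethyl]pent-4-en-2-ol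
Conditions: Mg turnings, MeOH, rt to 50 °C
Reagents that add atoms: none
Why: Reductive desulfonylation by electron transfer from magnesium, easy for a furfuryl-type sulfone; the hydroxyl is γ to sulfur, so no Julia-type elimination can occur, and the silyl ether and terminal alkene are inert.

Step 8
Reactants: 11 (2R)-1-{[tert-butyl(dimethyl)silyl]oxy}-2-[2-(3-methylfuran-2-yl)ethyl]pent-4-en-2-ol
Product: 12 5-[(3R)-3-({[tert-butyl(dimethyl)silyl]oxy}methyl)-3-hydroxyhex-5-en-1-yl]-4-methylfuran-2-carbaldehyde
Conditions: n-BuLi (2.3 equiv), TMEDA, THF, −78 to 0 °C; DMF, −78 °C to rt; aq NH4Cl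
Reagents that add atoms: N,N-dimethylformamide CN(C)C=O
Why: After deprotonation of the alcohol, the second equivalent lithiates the only free furan α-position (ring α-lithiation is far faster than allylic or lateral deprotonation), and DMF formylates the furyllithium.

Step 9
Reactants: 12 5-[(3R)-3-({[tert-butyl(dimethyl)silyl]oxy}methyl)-3-hydroxyhex-5-en-1-yl]-4-methylfuran-2-carbaldehyde; 13 trimethyl phosphonoacetate
Product: 14 methyl (2E)-3-{5-[(3R)-3-({[tert-butyl(dimethyl)silyl]oxy}methyl)-3-hydroxyhex-5-en-1-yl]-4-methylfuran-2-yl}prop-2-enoate
Conditions: LiCl, DBU, MeCN, rt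
Reagents that add atoms: none
Why: Horner–Wadsworth–Emmons olefination under Masamune–Roush conditions, which tolerate the free tertiary alcohol; the alkene geometry is irrelevant because it is reduced next.

Step 10
Reactants: 14 methyl (2E)-3-{5-[(3R)-3-({[tert-butyl(dimethyl)silyl]oxy}methyl)-3-hydroxyhex-5-en-1-yl]-4-methylfuran-2-yl}prop-2-enoate
Product: 15 methyl 3-{5-[(3R)-3-({[tert-butyl(dimethyl)silyl]oxy}methyl)-3-hydroxyhex-5-en-1-yl]-4-methylfuran-2-yl}propanoate
Conditions: Mg turnings, MeOH, 0 °C to rt
Reagents that add atoms: none
Why: Dissolving-metal conjugate reduction of an aryl-conjugated enoate; the isolated terminal alkene is not reduced, and the methyl ester matches the solvent so transesterification changes nothing.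

Step 11
Reactants: 15 methyl 3-{5-[(3R)-3-({[tert-butyl(dimethyl)silyl]oxy}methyl)-3-hydroxyhex-5-en-1-yl]-4-methylfuran-2-yl}propanoate
Product: 16 methyl 3-[(7R)-7-({[tert-butyl(dimethyl)silyl]oxy}methyl)-2-methoxy-4-methyl-7-(prop-2-en-1-yl)-1,6-dioxaspiro[4.4]non-3-en-2-yl]propanoate (epimers at both ketal carbons)
Conditions: undivided cell, reticulated vitreous carbon anode, Pt cathode, constant current (about 2.2 F/mol), Et4NOTs (0.1 M), 2,6-lutidine, MeOH, 0 °C
Reagents that add atoms: methanol CO
Why: Anodic two-electron oxidation of the furan with one internal and one external oxygen nucleophile: electron transfer gives the furan radical cation, the trialkylfuran being by far the most easily oxidized group in 15 (terminal alkene, ester and silyl ether oxidize much higher). The C10 hydroxyl attacks the tether-bearing α-carbon (C3) in a 5-exo closure that forms the C3–O bond and the oxolane; loss of a proton and a second electron gives the oxocarbenium ion at C6, which methanol caps. The closest known reaction is the electrolytic methoxylation of 3-(2-furyl)propanols to 2-methoxy-1,6-dioxaspiro[4.4]non-3-enes. The two new ketal centres (C3 and C6) are not controlled and need not be, because C6 becomes a ketone and C3 an equilibrating hemiketal, while C10 is untouched. The only selectivity needed is constitutional (internal alcohol at C3, methanol at C6); the five-membered tether secures it, and even a bis-methoxy by-product would converge to 18 on hydrolysis. The alkene can only be Z because C3–C6 stay in the five-membered ring, and C15 is already on C4. 2,6-Lutidine keeps the medium non-acidic so that the product ketal does not ionize and eliminate toward side-chain-substituted furans.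

Step 12
Reactants: 16 methyl 3-[(7R)-7-({[tert-butyl(dimethyl)silyl]oxy}methyl)-2-methoxy-4-methyl-7-(prop-2-en-1-yl)-1,6-dioxaspiro[4.4]non-3-en-2-yl]propanoate
Product: 17 methyl 3-[(7R)-7-({[tert-butyl(dimethyl)silyl]oxy}methyl)-2-methoxy-4-methyl-7-(2-oxoethyl)-1,6-dioxaspiro[4.4]non-3-en-2-yl]propanoate
Conditions: OsO4 (2 mol %), NaIO4, 2,6-lutidine, dioxane/H2O, rt
Reagents that add atoms: osmium tetroxide O=[Os](=O)(=O)=O (catalytic oxygen carrier); sodium periodate [Na+].[O-]I(=O)(=O)=O (terminal oxidant)
Why: Lemieux–Johnson cleavage: OsO4 dihydroxylates the unhindered monosubstituted alkene much faster than the trisubstituted ring alkene flanked by two ketal carbons, and periodate cleaves the diol; the lutidine buffer keeps the ketal intact.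

Step 13
Reactants: 17 methyl 3-[(7R)-7-({[tert-butyl(dimethyl)silyl]oxy}methyl)-2-methoxy-4-methyl-7-(2-oxoethyl)-1,6-dioxaspiro[4.4]non-3-en-2-yl]propanoate
Product: 18 methyl (5Z)-6-[(5R)-5-({[tert-butyl(dimethyl)silyl]oxy}methyl)-2-hydroxy-5-(2-oxoethyl)oxolan-2-yl]-4-oxohept-5-enoate (ring–chain tautomers)
Conditions: PPTS (cat.), acetone/H2O (10:1), 0 °C to rt
Reagents that add atoms: water O
Why: Acid-catalysed ketal hydrolysis: loss of methanol gives the oxygen-stabilized cation at C6, water adds, and the lactol opens to the C6 enone with C3 left as the cyclic hemiketal; the alkene stays Z because it is formed from the ring. The product should equilibrate with a spiro lactol and with a bicyclic lactol formed with the C8 aldehyde, all of which keep C3 ketalized; it is used at once.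

Step 14
Reactants: 18 methyl (5Z)-6-[(5R)-5-({[tert-butyl(dimethyl)silyl]oxy}methyl)-2-hydroxy-5-(2-oxoethyl)oxolan-2-yl]-4-oxohept-5-enoate
Product: 19 methyl 2-[(1S,2Z,5R,6R,8R)-8-({[tert-butyl(dimethyl)silyl]oxy}methyl)-1,6-dihydroxy-2-methyl-4-oxo-11-oxabicyclo[6.2.1]undec-2-en-5-yl]acetate
Conditions: Cy2BCl (2.2 equiv), Et3N (2.5 equiv), Et2O (2 mM), −78 to −20 °C; then pH 7 buffer, MeOH, H2O2, 0 °C
Reagents that add atoms: none
Why: Intramolecular boron aldol: Cy2BCl/Et3N gives the (E)-enol borinate of the C6 ketone toward C7, the only enolizable ketone position while C3 stays ketalized, and the chair transition state turns the E geometry into the anti relation of C11 and the C8 hydroxyl; one equivalent of boron reagent is taken up by the hemiketal hydroxyl. The Z alkene and the oxolane hold C7 and C8 within reach, and closure with C8–O on the face of the oxygen bridge is expected, though this facial outcome is the least secure stereochemical point of the route.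

Step 15
Reactants: 19 methyl 2-[(1S,2Z,5R,6R,8R)-8-({[tert-butyl(dimethyl)silyl]oxy}methyl)-1,6-dihydroxy-2-methyl-4-oxo-11-oxabicyclo[6.2.1]undec-2-en-5-yl]acetate
Product: 20 1,6-bis-O-triethylsilyl ether of 19 (germacrane positions O3 and O8)
Conditions: TESOTf (3 equiv), 2,6-lutidine, CH2Cl2, −78 to −20 °C
Reagents that add atoms: triethylsilyl trifluoromethanesulfonate CC[Si](CC)(CC)OS(=O)(=O)C(F)(F)F
Why: Silyl ether formation: O8 is capped before the C6 carbinol exists, so only O6 can later lactonize, and the hemiketal is held as a silyl ketal for the strongly basic methylenation; 2,6-lutidine is too weak a base to enolize the ketone.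

Step 16
Reactants: 20 1,6-bis-O-triethylsilyl ether of 19
Product: 22 bis-TES 6,12-lactone (cis-fused γ-lactone between O6 and C12; O6, C11 and O8 on the face of the oxygen bridge), via hydroxy ester 21 (not isolated)
Conditions: NaBH4, MeOH/THF, −40 °C; then PPTS (cat.), toluene, rt
Reagents that add atoms: none
Why: Borohydride 1,2-reduction (C4 is fully substituted, so conjugate addition does not compete); hydride should enter anti to the C8 branch on C7 (Felkin–Anh) and from the face opposite the oxygen bridge, which places O6 cis to C11. The C6 hydroxyl then closes onto C12 (lactonization), and because O8 is silylated only the 6,12-lactone can form.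

Step 17
Reactants: 22 bis-TES 6,12-lactone
Product: 25 bis-TES 11(13)-methylene lactone, via Mannich base 23 (not isolated), via methiodide 24 (not isolated)
Conditions: LiN(SiMe3)2, THF, −78 °C; CH2=NMe2+ I−, −78 °C to rt; then MeI, MeOH, rt; aq NaHCO3
Reagents that add atoms: Eschenmoser's salt C=[N+](C)C.[I-]; iodomethane CI (methyl group of intermediate 24 only)
Why: Mannich reaction of the lactone enolate with Eschenmoser's salt, quaternization and E1cB elimination give the α-methylene lactone; C11 ends sp2, so its configuration in 23 and 24 does not matter. No free hydroxyl or second ester is present, so the base meets only the lactone.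

Step 18
Reactants: 25 bis-TES 11(13)-methylene lactone
Product: 26 14-O-TBS 3,8-diol (the target lacking the acyl group, C14 still silylated)
Conditions: HF·pyridine, pyridine, THF, 0 °C
Reagents that add atoms: none
Why: Selective fluoride cleavage: the silyl ketal and the secondary TES ether are far more labile than the neopentyl-type primary TBS ether, which is kept to block C14 during acylation.

Step 19
Reactants: 26 14-O-TBS 3,8-diol; 27 (R)-2-methylbutanoic acid
Product: 28 14-O-TBS ether of the target
Conditions: DIC, DMAP (cat.), CH2Cl2, 0 °C to rt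
Reagents that add atoms: none
Why: Steglich esterification of the only secondary alcohol; the tertiary hemiketal hydroxyl is not acylated under these conditions, and low temperature with catalytic DMAP keeps the α-centre of the acid intact.

Step 20
Reactants: 28 14-O-TBS ether of the target
Product: 29 (3S,6S,7R,8R,10R)-3,10-epoxy-3,14-dihydroxy-8-[(2R)-2-methylbutanoyloxy]germacra-4Z,11(13)-dien-12,6-olide
Conditions: HF·pyridine, THF, 0 °C to rt
Reagents that add atoms: none
Why: Fluoride desilylation of the primary TBS ether; the acidic fluoride source leaves the methylene lactone, the ester and the hemiketal untouched.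

## Compound list

1 | 3-methylfuran-2-carboxylic acid | Cc1ccoc1C(=O)O | starting material
2 | (3-methylfuran-2-yl)methanol | Cc1ccoc1CO | intermediate
3 | 2-(chloromethyl)-3-methylfuran | Cc1ccoc1CCl | intermediate
4 | 3-methyl-2-[(phenylsulfonyl)methyl]furan | Cc1ccoc1CS(=O)(=O)c1ccccc1 | intermediate
5 | prop-2-yn-1-ol | C#CCO | starting material
6 | allylmagnesium bromide | C=CC[Mg]Br | starting material
7 | 2-methylidenepent-4-en-1-ol | C=CCC(=C)CO | intermediate
8 | (R)-[2-(prop-2-en-1-yl)oxiran-2-yl]methanol | OC[C@]1(CC=C)CO1 | intermediate
9 | (S)-tert-butyl(dimethyl){[2-(prop-2-en-1-yl)oxiran-2-yl]methoxy}silane | CC(C)(C)[Si](C)(C)OC[C@]1(CC=C)CO1 | intermediate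
10 | (2S)-1-{[tert-butyl(dimethyl)silyl]oxy}-2-[2-(3-methylfuran-2-yl)-2-(phenylsulfonyl)ethyl]pent-4-en-2-ol | Cc1ccoc1C(C[C@](O)(CO[Si](C)(C)C(C)(C)C)CC=C)S(=O)(=O)c1ccccc1 | intermediate
11 | (2R)-1-{[tert-butyl(dimethyl)silyl]oxy}-2-[2-(3-methylfuran-2-yl)ethyl]pent-4-en-2-ol | Cc1ccoc1CC[C@](O)(CO[Si](C)(C)C(C)(C)C)CC=C | intermediate
12 | 5-[(3R)-3-({[tert-butyl(dimethyl)silyl]oxy}methyl)-3-hydroxyhex-5-en-1-yl]-4-methylfuran-2-carbaldehyde | O=Cc1cc(C)c(CC[C@](O)(CO[Si](C)(C)C(C)(C)C)CC=C)o1 | intermediate
13 | trimethyl phosphonoacetate | COC(=O)CP(=O)(OC)OC | starting material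
14 | methyl (2E)-3-{5-[(3R)-3-({[tert-butyl(dimethyl)silyl]oxy}methyl)-3-hydroxyhex-5-en-1-yl]-4-methylfuran-2-yl}prop-2-enoate | COC(=O)/C=C/c1cc(C)c(CC[C@](O)(CO[Si](C)(C)C(C)(C)C)CC=C)o1 | intermediate
15 | methyl 3-{5-[(3R)-3-({[tert-butyl(dimethyl)silyl]oxy}methyl)-3-hydroxyhex-5-en-1-yl]-4-methylfuran-2-yl}propanoate | COC(=O)CCc1cc(C)c(CC[C@](O)(CO[Si](C)(C)C(C)(C)C)CC=C)o1 | intermediate
16 | methyl 3-[(7R)-7-({[tert-butyl(dimethyl)silyl]oxy}methyl)-2-methoxy-4-methyl-7-(prop-2-en-1-yl)-1,6-dioxaspiro[4.4]non-3-en-2-yl]propanoate | COC(=O)CCC1(OC)C=C(C)C2(CC[C@](CO[Si](C)(C)C(C)(C)C)(CC=C)O2)O1 | intermediate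
17 | methyl 3-[(7R)-7-({[tert-butyl(dimethyl)silyl]oxy}methyl)-2-methoxy-4-methyl-7-(2-oxoethyl)-1,6-dioxaspiro[4.4]non-3-en-2-yl]propanoate | COC(=O)CCC1(OC)C=C(C)C2(CC[C@](CO[Si](C)(C)C(C)(C)C)(CC=O)O2)O1 | intermediate
18 | methyl (5Z)-6-[(5R)-5-({[tert-butyl(dimethyl)silyl]oxy}methyl)-2-hydroxy-5-(2-oxoethyl)oxolan-2-yl]-4-oxohept-5-enoate | COC(=O)CCC(=O)/C=C(/C)C1(O)CC[C@](CO[Si](C)(C)C(C)(C)C)(CC=O)O1 | intermediate
19 | methyl 2-[(1S,2Z,5R,6R,8R)-8-({[tert-butyl(dimethyl)silyl]oxy}methyl)-1,6-dihydroxy-2-methyl-4-oxo-11-oxabicyclo[6.2.1]undec-2-en-5-yl]acetate | O=C1/C=C(/C)[C@]2(O)CC[C@](CO[Si](C)(C)C(C)(C)C)(C[C@@H](O)[C@H]1CC(=O)OC)O2 | intermediate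
20 | 1,6-bis-O-triethylsilyl ether of 19 (ring configuration unchanged) | O=C1/C=C(/C)[C@]2(O[Si](CC)(CC)CC)CC[C@](CO[Si](C)(C)C(C)(C)C)(C[C@@H](O[Si](CC)(CC)CC)[C@H]1CC(=O)OC)O2 | intermediate
21 | C6 alcohol of 20 (germacrane numbering), hydroxyl on the face of the oxygen bridge and cis to the acetate arm | O[C@H]1/C=C(/C)[C@]2(O[Si](CC)(CC)CC)CC[C@](CO[Si](C)(C)C(C)(C)C)(C[C@@H](O[Si](CC)(CC)CC)[C@H]1CC(=O)OC)O2 | intermediate
22 | 14-O-TBS-3,8-bis-O-TES-3,10-epoxy-3,8,14-trihydroxygermacr-4Z-en-12,6-olide, cis-fused lactone, configuration at C6, C7, C8 and C10 as in 29 | C1C(=O)O[C@H]2/C=C(/C)[C@]3(O[Si](CC)(CC)CC)CC[C@](CO[Si](C)(C)C(C)(C)C)(C[C@@H](O[Si](CC)(CC)CC)[C@@H]12)O3 | intermediate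
23 | 13-(dimethylamino) derivative of 22 (C11 epimers) | CN(C)CC1C(=O)O[C@H]2/C=C(/C)[C@]3(O[Si](CC)(CC)CC)CC[C@](CO[Si](C)(C)C(C)(C)C)(C[C@@H](O[Si](CC)(CC)CC)[C@@H]12)O3 | intermediate
24 | trimethylammonium iodide of 23 | C[N+](C)(C)CC1C(=O)O[C@H]2/C=C(/C)[C@]3(O[Si](CC)(CC)CC)CC[C@](CO[Si](C)(C)C(C)(C)C)(C[C@@H](O[Si](CC)(CC)CC)[C@@H]12)O3.[I-] | intermediate
25 | 11(13)-methylene lactone: 14-O-TBS-3,8-bis-O-TES-3,10-epoxy-3,8,14-trihydroxygermacra-4Z,11(13)-dien-12,6-olide | C=C1C(=O)O[C@H]2/C=C(/C)[C@]3(O[Si](CC)(CC)CC)CC[C@](CO[Si](C)(C)C(C)(C)C)(C[C@@H](O[Si](CC)(CC)CC)[C@@H]12)O3 | intermediate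
26 | (3S,6S,7R,8R,10R)-14-O-TBS-3,10-epoxy-3,8,14-trihydroxygermacra-4Z,11(13)-dien-12,6-olide | C=C1C(=O)O[C@H]2/C=C(/C)[C@]3(O)CC[C@](CO[Si](C)(C)C(C)(C)C)(C[C@@H](O)[C@@H]12)O3 | intermediate
27 | (R)-2-methylbutanoic acid | CC[C@@H](C)C(=O)O | starting material
28 | 14-O-tert-butyldimethylsilyl ether of 29 | C=C1C(=O)O[C@H]2/C=C(/C)[C@]3(O)CC[C@](CO[Si](C)(C)C(C)(C)C)(C[C@@H](OC(=O)[C@H](C)CC)[C@@H]12)O3 | intermediate
29 | (3S,6S,7R,8R,10R)-3,10-epoxy-3,14-dihydroxy-8-[(2R)-2-methylbutanoyloxy]germacra-4Z,11(13)-dien-12,6-olide | C=C1C(=O)O[C@H]2/C=C(/C)[C@]3(O)CC[C@](CO)(C[C@@H](OC(=O)[C@H](C)CC)[C@@H]12)O3 | target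

## Step count and least certain steps

Total: 20 steps. Longest linear sequence: 18 steps (steps 3–20, from 5 and 6); the branch from 1 runs 17 steps (steps 1, 2, 6–20).

**Step 11 (key step).** The electrolysis may stall through electrode passivation. The product ketal may also ionize if the anolyte turns acidic, and then eliminate toward side-chain-functionalized furans. Fallback with a different oxidant and mechanism: 15 is photooxygenated (O2, rose bengal, visible light, MeOH, −78 °C). Singlet oxygen adds across the furan in a [4+2] sense, and the C10 hydroxyl opens the endoperoxide to the spiro hydroperoxide F1. Me2S reduces this to the spiro lactol F2, which is the hydrolysed form of 16. Lemieux–Johnson cleavage of the terminal alkene of F2 (OsO4, NaIO4, 2,6-lutidine) then leads to 18, where the route is rejoined.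

**Step 14.** Several things may go wrong:
- The ring–chain tautomers of 18 may open at C3. The freed ketone would then enolize toward C2 and close a five-membered ring onto the aldehyde.
- The aldehyde may itself enolize and expel the C10 oxygen by β-elimination.
- Oligomerization may outrun ring closure.
- The ring may close on the wrong face relative to C10.

Fallback through a separately formed enol silane and an open transition state: 18 is treated with TMSOTf/Et3N at −78 °C. This gives the C6 trimethylsilyl dienol ether in which the aldehyde is held as the silylated bicyclic lactol and C3 stays ketalized, F3. BF3·OEt2 at high dilution and −78 °C then brings about an intramolecular Mukaiyama aldol reaction, and aqueous work-up returns to 19.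

**Step 16.** Hydride delivery to the C6 ketone may show poor facial selectivity, because no chelating group directs it once O8 is silylated. Fallback with 1,3-chelation control: 19 (free C8 hydroxyl) is reduced under Narasaka–Prasad conditions (Et2BOMe, NaBH4, THF/MeOH, −78 °C) to the syn diol F4. Acid-catalysed lactonization (PPTS, toluene) gives the 8-hydroxy-6,12-lactone F5. Any 8,12-lactone regioisomer formed alongside would be separated and re-equilibrated with base. Silylation of F5 with TESOTf/2,6-lutidine returns to 22.

**Step 6.** The stabilized furfuryl sulfone anion may open the hindered epoxide too slowly. Under BF3 the 2,2-disubstituted epoxide may rearrange to a carbonyl compound, or the silyl group may migrate. Fallback that builds C10 by catalyst-controlled ketone allylation instead: 2 is oxidized with MnO2 to 3-methylfuran-2-carbaldehyde F6. Horner–Wadsworth–Emmons reaction with dimethyl [3-(tert-butyldimethylsilyloxy)-2-oxopropyl]phosphonate (LiCl, DBU) gives the enone F7. Conjugate reduction with [(Ph3P)CuH]6 gives the ketone F8. Enantioselective allylboration of F8 (allylboronate with a chiral 3,3'-dibromo-BINOL catalyst chosen for the R product) gives 11. The enantiomeric purity would probably need upgrading.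

## Further compounds

F1 | step 11 | spiro hydroperoxide: methyl 3-[(7R)-7-({[tert-butyl(dimethyl)silyl]oxy}methyl)-2-hydroperoxy-4-methyl-7-(prop-2-en-1-yl)-1,6-dioxaspiro[4.4]non-3-en-2-yl]propanoate | COC(=O)CCC1(OO)C=C(C)C2(CC[C@](CO[Si](C)(C)C(C)(C)C)(CC=C)O2)O1
F2 | step 11 | spiro lactol: methyl 3-[(7R)-7-({[tert-butyl(dimethyl)silyl]oxy}methyl)-2-hydroxy-4-methyl-7-(prop-2-en-1-yl)-1,6-dioxaspiro[4.4]non-3-en-2-yl]propanoate | COC(=O)CCC1(O)C=C(C)C2(CC[C@](CO[Si](C)(C)C(C)(C)C)(CC=C)O2)O1
F3 | step 14 | C6 trimethylsilyl dienol ether of 18 with the aldehyde held as silylated 2,8-dioxabicyclo[3.2.1]octane lactol | COC(=O)CC=C(O[Si](C)(C)C)/C=C(/C)C12CC[C@](CO[Si](C)(C)C(C)(C)C)(CC(O[Si](C)(C)C)O1)O2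
F4 | step 16 | syn-6,8-diol methyl ester (C6 alcohol of 19) | O[C@H]1/C=C(/C)[C@]2(O)CC[C@](CO[Si](C)(C)C(C)(C)C)(C[C@@H](O)[C@H]1CC(=O)OC)O2
F5 | step 16 | 14-O-TBS-3,10-epoxy-3,8,14-trihydroxygermacr-4Z-en-12,6-olide | C1C(=O)O[C@H]2/C=C(/C)[C@]3(O)CC[C@](CO[Si](C)(C)C(C)(C)C)(C[C@@H](O)[C@@H]12)O3
F6 | step 6 | 3-methylfuran-2-carbaldehyde | Cc1ccoc1C=O
F7 | step 6 | (3E)-1-{[tert-butyl(dimethyl)silyl]oxy}-4-(3-methylfuran-2-yl)but-3-en-2-one | Cc1ccoc1/C=C/C(=O)CO[Si](C)(C)C(C)(C)C
F8 | step 6 | 1-{[tert-butyl(dimethyl)silyl]oxy}-4-(3-methylfuran-2-yl)butan-2-one | Cc1ccoc1CCC(=O)CO[Si](C)(C)C(C)(C)C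
A1 | alternative 1 | cyclodecane-3,8-dione lactone acetonide | C1C(=O)O[C@H]2C[C@H](C)C(=O)CC[C@]3(COC(C)(C)O3)CC(=O)[C@@H]12
A2 | alternative 1 | octalin lactone acetonide with the C3=C8 ring-fusion alkene | C1C(=O)O[C@H]2C[C@H](C)C4=C([C@@H]12)C[C@@]3(COC(C)(C)O3)CC4
A3 | alternative 2 | C2-sulfonyl bridged hemiketal | C1C(=O)O[C@H]2/C=C(/C)[C@]3(O)[C@@H](S(=O)(=O)c4ccccc4)C[C@](CO[Si](C)(C)C(C)(C)C)(C[C@@H](OC(=O)[C@H](C)CC)[C@@H]12)O3
A4 | alternative 2 | epoxy β-keto sulfone | C1C(=O)O[C@H]([C@H]1[C@H](OC(=O)[C@H](C)CC)C[C@@]2(CO[Si](C)(C)C(C)(C)C)CO2)/C=C(/C)C(=O)CS(=O)(=O)c1ccccc1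
A5 | alternative 3 | bicyclic homoallylic alcohol | C=C(CO[Si](C)(C)C(C)(C)C)[C@H]1[C@@H](O[Si](C)(C)C(C)(C)C)/C=C(/C)[C@]2(OC)CC[C@](CO[Si](C)(C)C(C)(C)C)(C[C@H]1O)O2
A6 | alternative 3 | thirteen-membered α-stannyl allyl ether | CCCC[Sn](CCCC)(CCCC)C1C[C@@]2(CO[Si](C)(C)C(C)(C)C)CC[C@](OC)(O2)/C(C)=C\[C@H](O[Si](C)(C)C(C)(C)C)C=C(CO[Si](C)(C)C(C)(C)C)CO1
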